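Fractions of the substrate charge per minute are the unit here, and you will follow the rate of target in that unit rather than what stands in the flask.

| flask | substrate | partner | temperature | remark | time |
|---|---|---|---|---|---|
| dusk | 0.11 M | 0.98 equiv | 0 °C | run made earlier |  |
| autumn | 0.11 M | 1.5 equiv | 25 °C | run made earlier |  |
| midnight | 0.17 M | 0.70 equiv | 0 °C | run made earlier |  |
| north | 0.11 M | 0.700 equiv | 25 °C |  | 15 min |
| east | 0.11 M | 0.700 equiv | 45 °C |  | 15 min |
| north-west | 0.11 M | 0.700 equiv | 5 °C |  | 15 min |

| run | time / min | target / % |
|---|---|---|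
| dusk | 5.00 | 17.5 |
| dusk | 10.0 | 22.2 |
| dusk | 15.0 | 26.6 |
| dusk | 20.0 | 27.8 |
| dusk | 30.0 | 31.5 |
| autumn | 0.667 | 32.6 |
| autumn | 1.33 | 41.3 |
| autumn | 2.00 | 46.2 |
| autumn | 3.00 | 51.0 |
| autumn | 5.00 | 61.5 |
| autumn | 10.0 | 76.7 |
| midnight | 6.00 | 18.8 |
| midnight | 15.0 | 21.4 |
| midnight | 30.0 | 24.5 |

(standard deviation of a reading: 1 percentage point)

- what was read earlier has a scatter of 1 percentage point, one standard deviation

1. the flask that comes out highest in amount of target, in percent of the substrate charged, or "all alike" when all lie within 1.5 percentage points (north / east / north-west / all alike)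
2. target at the end, in percent of the substrate charged, north
3. target at the end, in percent of the substrate charged, east
4. target at the end, in percent of the substrate charged, north-west

Call the target fraction x and the partner equivalents r. The autumn run climbs at 0.489 min⁻¹ up to its first reading, but at 0.0304 min⁻¹ between its last two. Try rate = c(1 − x)(r − x)/x, so that the target itself brakes the rate. In powers of ten, between autumn's first and last readings, the substrate factor costs 0.461 decades, the partner factor 0.205 and the brake 0.372.

The accumulated slowing is G = [r ln(1 − x/r) − ln(1 − x)]/(r − 1), and G = ct. Autumn's last reading gives 0.0765 min⁻¹. Midnight, with the partner share of the new flasks, gives 0.00228 min⁻¹ from its last reading, though its first gives 0.00593 min⁻¹, so the law is rough in this run. That is 1.53 decades between autumn and midnight, which differ in temperature, concentration and partner, and I read the gap as a temperature effect, which is an assumption.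

Spreading those decades evenly over temperature gives the braking constant of north-west, 0.00460 min⁻¹, and 1.27 min⁻¹ for east. I take one partner per target, so at 0.700 equiv in the new flasks partner is the limiting reagent and x stops at r.

My reckoning for north-west needs 13.1 min to reach 23.3% and 17.8 min to reach 26.2%, so 15 min falls between. North, on autumn's constant, needs 13.3 min for 56.0% and 19.4 min for 60.0%. East, on 1.27 min⁻¹, needs 5.36 min to come within a hundredth of its ceiling.

The forecast named east, with 56% for north, 69% for east and 28% for north-west, the last above my range, and said of east that “conversion nearly reaches the 70% partner limit”.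

The flasks gave 59.4% in north, 70.0% in east and 25.0% in north-west, so east is highest.

    substrate + partner ⇌ intermediate A (K = 11.0 M⁻¹, k = 0.760 M⁻¹ s⁻¹, Ea = 36.0 kJ mol⁻¹, ΔH = −20.0 kJ mol⁻¹)
    intermediate A → target (k = 0.00470 s⁻¹, Ea = 81.0 kJ mol⁻¹)
    intermediate A → intermediate B (k = 0.00970 s⁻¹, Ea = 68.0 kJ mol⁻¹)
    intermediate B ⇌ intermediate C (K = 0.200, k = 0.00120 s⁻¹, Ea = 73.0 kJ mol⁻¹, ΔH = 11.0 kJ mol⁻¹)
    intermediate C ⇌ intermediate D (K = 0.580, k = 0.00150 s⁻¹, Ea = 90.0 kJ mol⁻¹, ΔH = −3.00 kJ mol⁻¹)
    intermediate D → target (k = 0.00390 s⁻¹, Ea = 71.0 kJ mol⁻¹)
    (constants at 5 °C)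

East reached 70 percent conversion at 7.87 min, about half of its 15 min, and at the end it holds 70.0% target and 0% intermediate B. North-west at 15.0 min holds 35.9% intermediate B beside 25.0% target, yet its result read back gives c = 0.00480 min⁻¹ against the carried 0.00460 min⁻¹. A neighbour flask, north-west changed to 1.20 equiv partner, gave 35.3% in 15 min, where the carried constant asks 18.9 min.

(All runs are simulated with made-up constants, noise included.)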